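## Retrosynthetic overview

1. Target 39 comes from diol 38 by double acetylation; 38 from γ-lactone 35 by enolate hydroxylation trans to the C13 substituent; 35 from lactone 28 by one-carbon homologation and re-lactonisation onto the C14 hydroxyl.
2. Lactone 28 comes from butyrolactone 26 by trans-selective alkoxymethylation; 26 from Michael adduct 22 by acetal reduction and C8 deoxygenation.
3. Key disconnection C9–C11: intermolecular Michael addition of the lithium enolate of cis-hydroazulenone 19 to (5S)-5-menthyloxybutenolide 4, which sets quaternary C9 and C11.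
4. Ketone 19 comes from enone vinyl triflate 18 by intramolecular reductive Heck closure of the seven-membered ring; 18 from (+)-fenchone 5 by Beckmann fragmentation and chain extension.
5. Ring order: cyclopentane (from fenchone), then cycloheptane (step 11), then the first butyrolactone (steps 13–14), then the final γ-lactone (steps 18–23).

Assumption: names use the labels C1 (ring C bearing =CH2), C2–C4, C5 (CMe2), C6 and C10 (ring-fusion CH), C7, C8, C9 (C–CH3), C11 (side-chain CH), C12 (CH2O), C13, C14 (OCH2), C15 (C=O), C16 (CH–O); fenchone oxime is taken to fragment at its C1–C2 bond, as camphor oxime does.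

## Route

Step 1
Reactants: 1 furfural
Product: 2 5-hydroxyfuran-2(5H)-one (racemic)
Conditions: O2, hν (visible), tetraphenylporphyrin (cat.), MeOH, 20 °C
Reagents that add atoms: dioxygen, O=O
Why: Singlet-oxygen [4+2] photooxygenation of the furan followed by methanolysis of the endoperoxide expels the formyl carbon as methyl formate and gives the pseudo-acid; no stereocentre is controlled.

Step 2
Reactants: 2 5-hydroxyfuran-2(5H)-one; 3 (1S,2R,5S)-(+)-menthol
Product: 4 (5S)-5-[(1S,2R,5S)-menthyloxy]furan-2(5H)-one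
Conditions: camphorsulfonic acid (cat.), toluene, reflux, Dean–Stark; crystallisation (petroleum ether, −20 °C), mother liquor re-equilibrated with acid
Reagents that add atoms: none
Why: Acid-catalysed acetalisation gives both C5 epimers, which interconvert through the oxocarbenium ion while the (5S) epimer crystallises (crystallisation-induced asymmetric transformation), fixing the acetal stereocentre.

Step 3
Reactants: 5 (1S,4R)-(+)-fenchone
Product: 6 (1S,4R)-fenchone oxime
Conditions: NH2OH·HCl, NaOAc, EtOH/H2O, reflux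
Reagents that add atoms: hydroxylamine hydrochloride, [NH3+]O.[Cl-]
Why: Condensation of hydroxylamine with the hindered ketone gives the oxime without touching either stereocentre.

Step 4
Reactants: 6 (1S,4R)-fenchone oxime
Product: 8 (R)-2-methyl-2-(3-methylcyclopent-2-en-1-yl)propanenitrile, via oxime tosylate 7 (not isolated)
Conditions: TsCl, pyridine, 0 → 60 °C; alkene isomer purified on AgNO3–SiO2
Reagents that add atoms: none
Why: Beckmann fragmentation: the tosylate ionises with cleavage of the anti C1–C2 bond to the nitrile and a tertiary 1-methylcyclopentyl cation, which loses a proton to the trisubstituted ring alkene; fenchone C4 (future C6) is untouched.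

Step 5
Reactants: 8 (R)-2-methyl-2-(3-methylcyclopent-2-en-1-yl)propanenitrile
Product: 10 (R)-2-methyl-2-(3-methylcyclopent-2-en-1-yl)propanal, via aldimine 9 (not isolated)
Conditions: iBu2AlH, CH2Cl2, −78 °C; then 1 M HCl, 0 °C
Reagents that add atoms: water, O
Why: Partial hydride reduction of the tertiary nitrile stops at the imine stage, which is hydrolysed on work-up to the non-enolisable aldehyde.

Step 6
Reactants: 10 (R)-2-methyl-2-(3-methylcyclopent-2-en-1-yl)propanal; 11 [2-(2-methyl-1,3-dioxolan-2-yl)ethyl]triphenylphosphonium bromide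
Product: 13 2-methyl-2-{(2Z)-4-methyl-4-[(1R)-3-methylcyclopent-2-en-1-yl]pent-2-en-1-yl}-1,3-dioxolane, via phosphorus ylide 12 (not isolated)
Conditions: KN(SiMe3)2, THF, 0 °C; then 10, −78 → 20 °C
Reagents that add atoms: none
Why: Wittig olefination with a non-stabilised ylide gives the Z-alkene and adds C4–C1 with C1 masked as a ketal.

Step 7
Reactants: 13 Z-alkene ketal
Product: 14 2-methyl-2-{4-methyl-4-[(1R)-3-methylcyclopent-2-en-1-yl]pentyl}-1,3-dioxolane
Conditions: H2 (1 atm), RhCl(PPh3)3 (5 mol%), benzene, 20 °C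
Reagents that add atoms: none
Why: Homogeneous (Wilkinson) hydrogenation reduces the disubstituted chain alkene much faster than the trisubstituted ring alkene.

Step 8
Reactants: 14 saturated ketal
Product: 15 (R)-6-methyl-6-(3-methylcyclopent-2-en-1-yl)heptan-2-one
Conditions: pyridinium p-toluenesulfonate (cat.), acetone/H2O, 50 °C
Reagents that add atoms: water, O
Why: Acid-catalysed ketal hydrolysis frees the methyl ketone.

Step 9
Reactants: 15 (R)-6-methyl-6-(3-methylcyclopent-2-en-1-yl)heptan-2-one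
Product: 17 (R)-6-methyl-6-(3-methylcyclopent-2-en-1-yl)hept-1-en-2-yl trifluoromethanesulfonate, via potassium enolate 16 (not isolated)
Conditions: KN(SiMe3)2, THF, −78 °C; then PhNTf2, −78 → 0 °C; aq. NH4Cl
Reagents that add atoms: N-phenylbis(trifluoromethanesulfonimide), O=S(=O)(N(c1ccccc1)S(=O)(=O)C(F)(F)F)C(F)(F)F
Why: Kinetic deprotonation on the methyl side and O-triflation give the terminal enol triflate that later becomes C1 with its exocyclic methylene.

Step 10
Reactants: 17 cyclopentene enol triflate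
Product: 18 6-methyl-6-[(1R)-3-methyl-4-oxocyclopent-2-en-1-yl]hept-1-en-2-yl trifluoromethanesulfonate
Conditions: Pd(OH)2/C (5 mol%), t-BuOOH, K2CO3, CH2Cl2, 0 → 20 °C
Reagents that add atoms: tert-butyl hydroperoxide, CC(C)(C)OO
Why: Allylic C–H oxidation of the ring CH2 next to the methyl-bearing alkene carbon gives the 2-methylcyclopentenone; the hindered allylic methine (C6) is left alone.

Step 11
Reactants: 18 enone enol triflate
Product: 19 cis-fused (3aR,8aR)-1,4,4-trimethyl-8-methylideneoctahydroazulen-2(1H)-one (C8 ketone; C9 epimers)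
Conditions: Pd(OAc)2 (10 mol%), PPh3, HCO2Na, Bu4NCl, DMF, 80 °C
Reagents that add atoms: none
Why: Intramolecular reductive Heck reaction (7-exo conjugate carbopalladation, formate as hydride source) forms C1–C10; the tether from C6 delivers the vinyl group to its own face, which sets C10 with a cis ring fusion.

Step 12
Reactants: 19 cis-hydroazulenone
Product: 20 trimethylsilyl enol ether of 19 (C8–OSiMe3, C8=C9)
Conditions: Me3SiCl, Et3N, DMF, 110 °C
Reagents that add atoms: chlorotrimethylsilane, C[Si](C)(C)Cl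
Why: Thermodynamic silyl enol ether formation gives the more substituted enol ether, fixing the enolate regiochemistry and erasing the C9 epimers.

Step 13
Reactants: 20 silyl enol ether; 4 (5S)-5-menthyloxybutenolide
Product: 22 Michael adduct (C8 ketone; quaternary C9; C11 carrying the 4,5-trans 5-menthyloxybutyrolactone), via lithium enolate 21 (not isolated)
Conditions: MeLi (1.0 equiv), THF, 0 °C; then 4, −78 °C; aq. NH4Cl
Reagents that add atoms: none
Why: Michael addition: the tetrasubstituted enolate attacks the butenolide β-carbon from its convex face (cis to the ring-fusion hydrogens) and anti to the menthyloxy group, setting C9 and C11.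

Step 14
Reactants: 22 Michael adduct
Product: 24 hydroxy lactone (C8–OH epimers; lactone C12–O–C16(=O)), via hydroxy carboxylate salt 23 (not isolated)
Conditions: NaBH4, KOH, MeOH/H2O, 0 → 20 °C; then 2 M HCl (pH 2)
Reagents that add atoms: none
Why: Hydroxide opens the pseudo-ester to the aldehyde carboxylate, borohydride reduces the aldehyde and the C8 ketone, and acidification relactonises with loss of menthol; C11 is untouched.

Step 15
Reactants: 24 hydroxy lactone
Product: 25 O-phenyl thionocarbonate of 24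
Conditions: PhOC(S)Cl, pyridine, DMAP (cat.), CH2Cl2, 20 °C
Reagents that add atoms: O-phenyl chlorothionoformate, S=C(Cl)Oc1ccccc1
Why: Acylation of the hindered C8 alcohol prepares it for radical deoxygenation.

Step 16
Reactants: 25 thionocarbonate
Product: 26 (4R)-4-[(1R,3aR,8aS)-1,4,4-trimethyl-8-methylidenedecahydroazulen-1-yl]oxolan-2-one
Conditions: Bu3SnH, AIBN (cat.), toluene, 110 °C
Reagents that add atoms: none
Why: Barton–McCombie deoxygenation removes the C8 oxygen through a secondary radical without affecting any stereocentre.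

Step 17
Reactants: 26 butyrolactone
Product: 28 trans-3-[(4-methoxybenzyloxy)methyl] derivative of 26, via lithium lactone enolate 27 (not isolated)
Conditions: LiN(iPr)2, THF, −78 °C; then 4-MeOC6H4CH2OCH2Cl, −78 → −40 °C
Reagents that add atoms: 4-methoxybenzyl chloromethyl ether, COc1ccc(COCCl)cc1
Why: Enolate alkylation of the β-substituted butyrolactone occurs anti to the bulky C11 substituent, setting C13 (trans) and adding C14.

Step 18
Reactants: 28 alkylated lactone
Product: 29 lactol of 28 (anomers)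
Conditions: iBu2AlH (1.1 equiv), CH2Cl2, −78 °C; aq. KNaC4H4O6
Reagents that add atoms: none
Why: Low-temperature hydride reduction of the lactone stops at the lactol.

Step 19
Reactants: 29 lactol
Product: 30 enol ether alcohol (C16=C15 methyl enol ether, E/Z; C12–OH; C14–OPMB)
Conditions: [Ph3PCH2OMe]Cl, KN(SiMe3)2, THF, 0 °C; then 29, 0 → 20 °C
Reagents that add atoms: (methoxymethyl)triphenylphosphonium chloride, COC[P+](c1ccccc1)(c1ccccc1)c1ccccc1.[Cl-]
Why: Wittig methoxymethylenation of the open hydroxy-aldehyde form adds C15 and frees the C12 hydroxyl.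

Step 20
Reactants: 30 enol ether alcohol
Product: 31 tert-butyldimethylsilyl ether of 30
Conditions: t-BuMe2SiCl, imidazole, DMF, 20 °C
Reagents that add atoms: tert-butyldimethylsilyl chloride, CC(C)(C)[Si](C)(C)Cl
Why: Silylation protects the primary C12 hydroxyl so that it cannot compete in the later ring closure or in the enolate step.

Step 21
Reactants: 31 silyl ether
Product: 32 aldehyde (C15 aldehyde; C12–OTBS; C14–OPMB)
Conditions: pyridinium p-toluenesulfonate (cat.), acetone/H2O (10:1), 40 °C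
Reagents that add atoms: water, O
Why: Mild acid hydrolysis of the enol ether unmasks the homologated aldehyde.

Step 22
Reactants: 32 aldehyde
Product: 34 lactol (ring C13–C14–O–C15–C16; anomers; C12–OTBS), via hydroxy aldehyde 33 (not isolated)
Conditions: DDQ, CH2Cl2/pH 7 buffer, 0 °C
Reagents that add atoms: none
Why: Oxidative cleavage of the 4-methoxybenzyl ether frees the C14 hydroxyl, which closes onto the C15 aldehyde as the five-membered lactol.

Step 23
Reactants: 34 lactol
Product: 35 γ-lactone (C15 carbonyl; C12–OTBS)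
Conditions: Pr4N[RuO4] (5 mol%), N-methylmorpholine N-oxide, 4 Å sieves, CH2Cl2, 20 °C
Reagents that add atoms: none
Why: Ley–Griffith oxidation converts the lactol into the γ-lactone.

Step 24
Reactants: 35 γ-lactone
Product: 37 α-hydroxy lactone (C16–OH trans to the C13 substituent), via potassium lactone enolate 36 (not isolated)
Conditions: KN(SiMe3)2, THF, −78 °C; then 2-(phenylsulfonyl)-3-phenyloxaziridine, −78 °C; aq. NH4Cl
Reagents that add atoms: 2-(phenylsulfonyl)-3-phenyloxaziridine, O=S(=O)(N1OC1c1ccccc1)c1ccccc1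
Why: Davis oxidation of the lactone enolate occurs anti to the C13 substituent, setting C16 (trans).

Step 25
Reactants: 37 α-hydroxy lactone
Product: 38 diol (C12–OH, C16–OH)
Conditions: HF·pyridine, THF, 0 → 20 °C
Reagents that add atoms: none
Why: Fluoride cleavage of the silyl ether under mildly acidic conditions avoids translactonisation.

Step 26
Reactants: 38 diol
Product: 39 (3S,4R)-4-{(1R)-2-(acetyloxy)-1-[(1R,3aR,8aS)-1,4,4-trimethyl-8-methylidenedecahydroazulen-1-yl]ethyl}-2-oxooxolan-3-yl acetate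
Conditions: Ac2O, pyridine, DMAP (cat.), CH2Cl2, 0 → 20 °C
Reagents that add atoms: acetic anhydride, CC(=O)OC(C)=O
Why: Acetylation of the primary and secondary hydroxyls gives the target.

## Compound list

1 | furfural | O=Cc1ccco1 | starting material
2 | 5-hydroxyfuran-2(5H)-one (racemic) | O=C1C=CC(O)O1 | intermediate
3 | (1S,2R,5S)-(+)-menthol | C[C@H]1CC[C@@H]([C@H](C1)O)C(C)C | starting material
4 | (5S)-5-[(1S,2R,5S)-menthyloxy]furan-2(5H)-one | O=C1C=C[C@@H](O[C@H]2C[C@@H](C)CC[C@@H]2C(C)C)O1 | intermediate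
5 | (1S,4R)-(+)-fenchone | CC1(C)[C@@H]2CC[C@@](C)(C2)C1=O | starting material
6 | (1S,4R)-fenchone oxime | CC1(C)[C@@H]2CC[C@@](C)(C2)C1=NO | intermediate
7 | fenchone oxime O-tosylate | CC1(C)[C@@H]2CC[C@@](C)(C2)C1=NOS(=O)(=O)c1ccc(C)cc1 | intermediate
8 | (R)-2-methyl-2-(3-methylcyclopent-2-en-1-yl)propanenitrile | N#CC(C)(C)[C@H]1C=C(C)CC1 | intermediate
9 | (R)-2-methyl-2-(3-methylcyclopent-2-en-1-yl)propan-1-imine | N=CC(C)(C)[C@H]1C=C(C)CC1 | intermediate
10 | (R)-2-methyl-2-(3-methylcyclopent-2-en-1-yl)propanal | O=CC(C)(C)[C@H]1C=C(C)CC1 | intermediate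
11 | [2-(2-methyl-1,3-dioxolan-2-yl)ethyl]triphenylphosphonium bromide | CC1(CC[P+](c2ccccc2)(c2ccccc2)c2ccccc2)OCCO1.[Br-] | starting material
12 | [2-(2-methyl-1,3-dioxolan-2-yl)ethylidene]triphenylphosphorane | CC1(CC=P(c2ccccc2)(c2ccccc2)c2ccccc2)OCCO1 | intermediate
13 | 2-methyl-2-{(2Z)-4-methyl-4-[(1R)-3-methylcyclopent-2-en-1-yl]pent-2-en-1-yl}-1,3-dioxolane | CC1(C/C=C\C(C)(C)[C@H]2C=C(C)CC2)OCCO1 | intermediate
14 | 2-methyl-2-{4-methyl-4-[(1R)-3-methylcyclopent-2-en-1-yl]pentyl}-1,3-dioxolane | CC1(CCCC(C)(C)[C@H]2C=C(C)CC2)OCCO1 | intermediate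
15 | (R)-6-methyl-6-(3-methylcyclopent-2-en-1-yl)heptan-2-one | CC(=O)CCCC(C)(C)[C@H]1C=C(C)CC1 | intermediate
16 | potassium enolate of 15 (terminal) | C=C([O-])CCCC(C)(C)[C@H]1C=C(C)CC1.[K+] | intermediate
17 | (R)-6-methyl-6-(3-methylcyclopent-2-en-1-yl)hept-1-en-2-yl trifluoromethanesulfonate | C=C(OS(=O)(=O)C(F)(F)F)CCCC(C)(C)[C@H]1C=C(C)CC1 | intermediate
18 | 6-methyl-6-[(1R)-3-methyl-4-oxocyclopent-2-en-1-yl]hept-1-en-2-yl trifluoromethanesulfonate | C=C(OS(=O)(=O)C(F)(F)F)CCCC(C)(C)[C@H]1C=C(C)C(=O)C1 | intermediate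
19 | cis-fused (3aR,8aR)-1,4,4-trimethyl-8-methylideneoctahydroazulen-2(1H)-one, C9 epimers | C=C1CCCC(C)(C)[C@@H]2CC(=O)C(C)[C@H]12 | intermediate
20 | trimethylsilyl enol ether of 19 (C8=C9) | C=C1CCCC(C)(C)[C@@H]2CC(O[Si](C)(C)C)=C(C)[C@H]12 | intermediate
21 | lithium enolate of 19 (C8=C9) | C=C1CCCC(C)(C)[C@@H]2CC([O-])=C(C)[C@H]12.[Li+] | intermediate
22 | Michael adduct: C8-oxo hydroazulene joined at C9 to C4 of (4,5-trans)-5-menthyloxyoxolan-2-one | C=C1CCCC(C)(C)[C@@H]2CC(=O)[C@@](C)([C@@H]3[C@@H](O[C@H]4C[C@@H](C)CC[C@@H]4C(C)C)OC(=O)C3)[C@H]12 | intermediate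
23 | potassium hydroxy carboxylate (C8–OH, C12–OH, C16 carboxylate) | C=C1CCCC(C)(C)[C@@H]2CC(O)[C@@](C)([C@H](CO)CC(=O)[O-])[C@H]12.[K+] | intermediate
24 | hydroxy lactone (C8–OH epimers) | C=C1CCCC(C)(C)[C@@H]2CC(O)[C@@](C)([C@@H]3COC(=O)C3)[C@H]12 | intermediate
25 | O-phenyl thionocarbonate of 24 | C=C1CCCC(C)(C)[C@@H]2CC(OC(=S)Oc4ccccc4)[C@@](C)([C@@H]3COC(=O)C3)[C@H]12 | intermediate
26 | (4R)-4-[(1R,3aR,8aS)-1,4,4-trimethyl-8-methylidenedecahydroazulen-1-yl]oxolan-2-one | C=C1CCCC(C)(C)[C@@H]2CC[C@@](C)([C@@H]3COC(=O)C3)[C@H]12 | intermediate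
27 | lithium enolate of 26 | C=C1CCCC(C)(C)[C@@H]2CC[C@@](C)([C@@H]3COC([O-])=C3)[C@H]12.[Li+] | intermediate
28 | trans-3-[(4-methoxybenzyloxy)methyl] derivative of 26 | C=C1CCCC(C)(C)[C@@H]2CC[C@@](C)([C@@H]3COC(=O)[C@H]3COCc3ccc(OC)cc3)[C@H]12 | intermediate
29 | lactol of 28 (anomers) | C=C1CCCC(C)(C)[C@@H]2CC[C@@](C)([C@@H]3COC(O)[C@H]3COCc3ccc(OC)cc3)[C@H]12 | intermediate
30 | enol ether alcohol (E/Z; C12–OH; C14–OPMB) | C=C1CCCC(C)(C)[C@@H]2CC[C@@](C)([C@H](CO)[C@H](COCc3ccc(OC)cc3)C=COC)[C@H]12 | intermediate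
31 | tert-butyldimethylsilyl ether of 30 | C=C1CCCC(C)(C)[C@@H]2CC[C@@](C)([C@H](CO[Si](C)(C)C(C)(C)C)[C@H](COCc3ccc(OC)cc3)C=COC)[C@H]12 | intermediate
32 | aldehyde (C15 aldehyde; C12–OTBS; C14–OPMB) | C=C1CCCC(C)(C)[C@@H]2CC[C@@](C)([C@H](CO[Si](C)(C)C(C)(C)C)[C@H](COCc3ccc(OC)cc3)CC=O)[C@H]12 | intermediate
33 | hydroxy aldehyde (C14–OH; C15 aldehyde) | C=C1CCCC(C)(C)[C@@H]2CC[C@@](C)([C@H](CO[Si](C)(C)C(C)(C)C)[C@H](CO)CC=O)[C@H]12 | intermediate
34 | lactol (anomers; C12–OTBS) | C=C1CCCC(C)(C)[C@@H]2CC[C@@](C)([C@H](CO[Si](C)(C)C(C)(C)C)[C@@H]3COC(O)C3)[C@H]12 | intermediate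
35 | γ-lactone (C12–OTBS) | C=C1CCCC(C)(C)[C@@H]2CC[C@@](C)([C@H](CO[Si](C)(C)C(C)(C)C)[C@@H]3COC(=O)C3)[C@H]12 | intermediate
36 | potassium enolate of 35 | C=C1CCCC(C)(C)[C@@H]2CC[C@@](C)([C@H](CO[Si](C)(C)C(C)(C)C)[C@@H]3COC([O-])=C3)[C@H]12.[K+] | intermediate
37 | α-hydroxy lactone (C16–OH trans to C13 substituent; C12–OTBS) | C=C1CCCC(C)(C)[C@@H]2CC[C@@](C)([C@H](CO[Si](C)(C)C(C)(C)C)[C@@H]3COC(=O)[C@H]3O)[C@H]12 | intermediate
38 | diol (C12–OH, C16–OH) | C=C1CCCC(C)(C)[C@@H]2CC[C@@](C)([C@H](CO)[C@@H]3COC(=O)[C@H]3O)[C@H]12 | intermediate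
39 | (3S,4R)-4-{(1R)-2-(acetyloxy)-1-[(1R,3aR,8aS)-1,4,4-trimethyl-8-methylidenedecahydroazulen-1-yl]ethyl}-2-oxooxolan-3-yl acetate | C=C1CCCC(C)(C)[C@@H]2CC[C@@](C)([C@H](COC(C)=O)[C@@H]3COC(=O)[C@H]3OC(C)=O)[C@H]12 | target

## Step count and risks

Total step count: 26 (2 for the butenolide, 24 from fenchone). Longest linear sequence: 24 steps (5 to 39).

**Step 4 (Beckmann fragmentation).** The proton loss may favour the alkene isomer with the double bond remote from the side chain, and the C–C bond that cleaves is assumed rather than proven. Fallback, starting again from oxime 6 and returning at enone 18: the isomeric nitrile 2-methyl-2-(3-methylcyclopent-3-en-1-yl)propanenitrile F1 is not discarded. It is reduced with iBu2AlH to the aldehyde F2, olefinated with ylide 12 to the Z-alkene ketal F3, hydrogenated over RhCl(PPh3)3 to the saturated ketal F4, hydrolysed to the methyl ketone F5 and triflated to the enol triflate F6. The enone is then installed by an oxidation-state detour instead of allylic oxidation: hydroboration–oxidation of the ring alkene (BH3·SMe2, then NaBO3) gives the cyclopentanol F7, Dess–Martin oxidation gives the 2-methylcyclopentanone F8, and dehydrogenation towards the more substituted side (IBX, DMSO, 70 °C) gives 18.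

**Step 11 (seven-membered reductive Heck closure).** Direct reduction of the vinyl triflate or a slow 7-exo insertion could defeat it. Fallback, setting out from cyclopentene triflate 17 (so that step 10 is skipped) and returning at ketone 19: a conventional intramolecular Heck reaction (Pd(OAc)2, PPh3, Ag2CO3, MeCN, 80 °C) with β-hydride elimination into the five-membered ring gives the cis-fused diene F9. Epoxidation of its trisubstituted alkene with mCPBA (NaHCO3, −20 °C) gives the epoxide F10, and BF3·OEt2 at −78 °C (Meinwald rearrangement by hydride shift) gives 19.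

**Step 13 (Michael addition forming the quaternary centre).** The hindered enolate may add sluggishly or deprotonate the acetal carbon of 4. Fallback, setting out from butenolide 4 and returning at adduct 22: bromine addition gives the dibromo lactone F11, and triethylamine eliminates HBr to the doubly activated 3-bromo-5-menthyloxybutenolide F12. Lithium enolate 21 adds to it at −78 °C to give the bromo lactone adduct F13, and Zn in AcOH removes the bromine to give 22.

Further compounds
F1 | step 4 | 2-methyl-2-(3-methylcyclopent-3-en-1-yl)propanenitrile | N#CC(C)(C)[C@@H]1CC=C(C)C1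
F2 | step 4 | 2-methyl-2-(3-methylcyclopent-3-en-1-yl)propanal | O=CC(C)(C)[C@@H]1CC=C(C)C1
F3 | step 4 | 2-methyl-2-[(2Z)-4-methyl-4-(3-methylcyclopent-3-en-1-yl)pent-2-en-1-yl]-1,3-dioxolane | CC1(C/C=C\C(C)(C)[C@@H]2CC=C(C)C2)OCCO1
F4 | step 4 | 2-methyl-2-[4-methyl-4-(3-methylcyclopent-3-en-1-yl)pentyl]-1,3-dioxolane | CC1(CCCC(C)(C)[C@@H]2CC=C(C)C2)OCCO1
F5 | step 4 | 6-methyl-6-(3-methylcyclopent-3-en-1-yl)heptan-2-one | CC(=O)CCCC(C)(C)[C@@H]1CC=C(C)C1
F6 | step 4 | 6-methyl-6-(3-methylcyclopent-3-en-1-yl)hept-1-en-2-yl trifluoromethanesulfonate | C=C(OS(=O)(=O)C(F)(F)F)CCCC(C)(C)[C@@H]1CC=C(C)C1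
F7 | step 4 | 6-(3-hydroxy-4-methylcyclopentyl)-6-methylhept-1-en-2-yl trifluoromethanesulfonate | C=C(OS(=O)(=O)C(F)(F)F)CCCC(C)(C)[C@@H]1CC(O)C(C)C1
F8 | step 4 | 6-methyl-6-(3-methyl-4-oxocyclopentyl)hept-1-en-2-yl trifluoromethanesulfonate | C=C(OS(=O)(=O)C(F)(F)F)CCCC(C)(C)[C@@H]1CC(=O)C(C)C1
F9 | step 11 | cis-fused 1,4,4-trimethyl-8-methylidene-3,3a,4,5,6,7,8,8a-octahydroazulene | C=C1CCCC(C)(C)[C@@H]2CC=C(C)[C@H]12
F10 | step 11 | 1,2-epoxide of F9 | C=C1CCCC(C)(C)[C@@H]2CC3OC3(C)[C@H]12
F11 | step 13 | 3,4-dibromo-(5S)-5-menthyloxyoxolan-2-one | O=C1C(Br)C(Br)[C@@H](O[C@H]2C[C@@H](C)CC[C@@H]2C(C)C)O1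
F12 | step 13 | 3-bromo-(5S)-5-menthyloxyfuran-2(5H)-one | O=C1C(Br)=C[C@@H](O[C@H]2C[C@@H](C)CC[C@@H]2C(C)C)O1
F13 | step 13 | 3-bromo analogue of adduct 22 | C=C1CCCC(C)(C)[C@@H]2CC(=O)[C@@](C)([C@@H]3[C@@H](O[C@H]4C[C@@H](C)CC[C@@H]4C(C)C)OC(=O)C3Br)[C@H]12
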